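**Retrosynthetic overview**

- Feature: ring A is a hexasubstituted benzene (C1 phenethyl, C2/C4/C6 4-oxybenzyl, C3 OH, C5 OMe) whose two oxygens are meta. C5 lies between C4 and C6, so it can be one carbon (CO) stitched between the ends of an open C6–C1–C2–C3–C4 chain, with the C3 oxygen delivered by a migrating ester.
- Key disconnection: C4–C5 and C5–C6, by rhodium-catalysed carbonylative [5+1] closure of the tertiary 3-pivaloyloxy-1,4-enyne 16; the aroyl cap on its alkyne becomes the C4 benzyl carbon. Ring A is the only ring made; the four outer benzene rings are bought.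
- Enyne 16: C3 and C4 come from acetylene added to enone 10 (O-pivaloylated in the same flask), followed by acyl Sonogashira coupling with 4-benzyloxybenzoyl chloride. Enone 10 comes from an HWE olefination (C1=C6), a Weinreb amide and a benzylic Grignard reagent.
- After ring closure: methylation of the free C5 phenol, LiAlH4 (pivalate off, ketone to carbinol), ionic deoxygenation to the C4 benzyl group, hydrogenolysis of three benzyl ethers.

Key step: step 8

Remark on the chemistry: the target is achiral. The carbinol centre of the enyne is carried racemic, and the E alkene geometry (aimed at and drawn) is erased when ring A aromatises, so a minor Z isomer could be carried through.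

**Route**

Step 1
Reactants: 1 3-methoxyphenethyl bromide; 2 triethyl phosphonoacetate
Product: 3 ethyl 2-(diethoxyphosphoryl)-4-(3-methoxyphenyl)butanoate (racemic)
Conditions: NaH, DMF, 0 → 60 °C (2 in excess)
Reagents that add atoms: none
Why: SN2 alkylation of the sodium phosphonoacetate carbanion by the primary bromide, with excess phosphonate holding back dialkylation and loss of HBr; the new stereocentre is racemic and disappears in step 3.

Step 2
Reactants: 4 2-(4-benzyloxyphenyl)ethanol
Product: 5 (4-benzyloxyphenyl)acetaldehyde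
Conditions: Dess–Martin periodinane, CH2Cl2, 0 °C → rt; used at once
Reagents that add atoms: none
Why: Dess–Martin oxidation stops at the aldehyde under near-neutral, non-enolising conditions, which suits the sensitive arylacetaldehyde.

Step 3
Reactants: 3 ethyl 2-(diethoxyphosphoryl)-4-(3-methoxyphenyl)butanoate; 5 (4-benzyloxyphenyl)acetaldehyde
Product: 6 ethyl (E)-4-(4-benzyloxyphenyl)-2-[2-(3-methoxyphenyl)ethyl]but-2-enoate
Conditions: NaH (slightly less than 3), THF, 0 °C; then 5, −78 → 0 °C
Reagents that add atoms: none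
Why: Horner–Wadsworth–Emmons olefination, in which reversible addition of the stabilised phosphonate anion should favour the E enoate (ester trans to the new CH2Ar group); adding the aldehyde cold to the preformed anion without free base limits aldol reaction and double-bond migration.

Step 4
Reactants: 6 ethyl (E)-4-(4-benzyloxyphenyl)-2-[2-(3-methoxyphenyl)ethyl]but-2-enoate
Product: 7 (E)-4-(4-benzyloxyphenyl)-N-methoxy-2-[2-(3-methoxyphenyl)ethyl]-N-methylbut-2-enamide
Conditions: MeNHOMe·HCl, AlMe3, CH2Cl2, 0 °C → rt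
Reagents that add atoms: N,O-dimethylhydroxylamine hydrochloride, SMILES CNOC.Cl
Why: Weinreb aminolysis of the ester by the aluminium amide made from AlMe3 and the amine salt, a Lewis-acidic and non-basic reagent that should leave the position and geometry of the alkene untouched.

Step 5
Reactants: 7 (E)-4-(4-benzyloxyphenyl)-N-methoxy-2-[2-(3-methoxyphenyl)ethyl]-N-methylbut-2-enamide; 8 4-benzyloxybenzyl chloride
Product: 10 (E)-1,5-bis(4-benzyloxyphenyl)-3-[2-(3-methoxyphenyl)ethyl]pent-3-en-2-one, via 4-benzyloxybenzylmagnesium chloride 9 (not isolated)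
Conditions: 8, Mg, THF, 0 °C (slow addition); then 7, −78 → 0 °C; aq. NH4Cl
Reagents that add atoms: none
Why: Weinreb ketone synthesis, in which the benzylic Grignard reagent adds once and the chelated tetrahedral adduct survives until work-up, so there is no over-addition and the enolisable ketone never meets the organometallic.

Step 6
Reactants: 10 (E)-1,5-bis(4-benzyloxyphenyl)-3-[2-(3-methoxyphenyl)ethyl]pent-3-en-2-one; 11 acetylene
Product: 14 racemic (E)-3-(4-benzyloxybenzyl)-6-(4-benzyloxyphenyl)-4-[2-(3-methoxyphenyl)ethyl]hex-4-en-1-yn-3-yl pivalate, via lithium acetylide 12 (not isolated), via lithium alkoxide of the tertiary carbinol 13 (not isolated)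
Conditions: 11 (excess), n-BuLi, THF, −78 °C; then 10, −78 °C; then PivCl, −78 °C → rt
Reagents that add atoms: pivaloyl chloride, SMILES CC(C)(C)C(=O)Cl
Why: 1,2-addition of the small, weakly basic monolithium acetylide to the ketone, then O-acylation of the tertiary lithium alkoxide before it is protonated (the usual way to hindered tertiary propargylic esters); the new quaternary centre is racemic and later becomes the sp2 carbon C2.

Step 7
Reactants: 14 racemic (E)-3-(4-benzyloxybenzyl)-6-(4-benzyloxyphenyl)-4-[2-(3-methoxyphenyl)ethyl]hex-4-en-1-yn-3-yl pivalate; 15 4-benzyloxybenzoyl chloride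
Product: 16 racemic (E)-4-(4-benzyloxybenzyl)-1,7-bis(4-benzyloxyphenyl)-5-[2-(3-methoxyphenyl)ethyl]-1-oxohept-5-en-2-yn-4-yl pivalate
Conditions: PdCl2(PPh3)2 (2 mol%), CuI (4 mol%), Et3N, THF, rt
Reagents that add atoms: none
Why: acyl Sonogashira coupling (oxidative addition of the aroyl chloride to zerovalent palladium, transmetalation from the copper acetylide, reductive elimination) at room temperature, where the propargylic pivalate should not ionise, and the fully substituted carbinol carbon has no hydrogen through which the ynone could isomerise to an allenone.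

Step 8
Reactants: 16 racemic (E)-4-(4-benzyloxybenzyl)-1,7-bis(4-benzyloxyphenyl)-5-[2-(3-methoxyphenyl)ethyl]-1-oxohept-5-en-2-yn-4-yl pivalate; 17 carbon monoxide
Product: 20 2-(4-benzyloxybenzoyl)-4,6-bis(4-benzyloxybenzyl)-3-hydroxy-5-[2-(3-methoxyphenyl)ethyl]phenyl pivalate, via dienylketene 18 (not isolated), via cyclohexa-2,4-dienone 19 (not isolated)
Conditions: [Rh(CO)2Cl]2 (5 mol%), CO (1 atm), 1,2-dichloroethane, 80 °C
Reagents that add atoms: none
Why: Proposed new method: monovalent rhodium should bind the alkyne of 16 so that the pivalate carbonyl oxygen adds to the alkyne carbon next to the carbinol carbon (beta to the aroyl carbonyl), and opening of the resulting dioxolenium ring with cleavage of the tertiary C–O bond should give a rhodium carbene on the aroyl-bearing carbon, conjugated with the new enol pivalate and the trisubstituted alkene; uptake of CO at the carbene should then form C4–C5 and release dienylketene 18. The closest known reaction type is the [Rh(CO)2Cl]2-catalysed [5+1] carbonylation of secondary 3-acyloxy-1,4-enynes to resorcinol monoesters, which has not been shown for a tertiary ester with every carbon of the five-carbon unit substituted. Ring A is closed by thermal six-electron electrocyclisation of 18 (ketene carbon onto the alkene terminus, forming C5–C6; the equivalent metal-bound path is CO insertion into a rhodacyclohexadiene and reductive elimination), and dienone 19 aromatises by shift of the C6 hydrogen to oxygen. No stereocentre is created: the carbinol centre of 16 becomes sp2 C2 and the alkene geometry is erased, the E isomer being preferred only because it places hydrogen and not the benzyl group inside the closing triene. The step needs 1,2- and not 1,3-acyloxy migration, which the electron-poor ynone should secure by making the internal alkyne carbon the Michael-type acceptor for the ester oxygen; the two ring oxygens then emerge differentiated, as C3 pivalate and free C5 phenol.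

Step 9
Reactants: 20 2-(4-benzyloxybenzoyl)-4,6-bis(4-benzyloxybenzyl)-3-hydroxy-5-[2-(3-methoxyphenyl)ethyl]phenyl pivalate
Product: 21 2-(4-benzyloxybenzoyl)-4,6-bis(4-benzyloxybenzyl)-3-methoxy-5-[2-(3-methoxyphenyl)ethyl]phenyl pivalate
Conditions: MeI, K2CO3, DMF, 40 °C
Reagents that add atoms: iodomethane, SMILES CI
Why: Williamson O-methylation of the only free phenol (C5), while the C3 oxygen stays masked as a hindered pivalate that sits meta to C5 and so cannot transfer its acyl group.

Step 10
Reactants: 21 2-(4-benzyloxybenzoyl)-4,6-bis(4-benzyloxybenzyl)-3-methoxy-5-[2-(3-methoxyphenyl)ethyl]phenyl pivalate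
Product: 22 racemic 2,4-bis(4-benzyloxybenzyl)-6-[(4-benzyloxyphenyl)(hydroxy)methyl]-5-methoxy-3-[2-(3-methoxyphenyl)ethyl]phenol
Conditions: LiAlH4, THF, 0 °C → reflux; Rochelle salt work-up
Reagents that add atoms: none
Why: hydride reduction with LiAlH4, which cleaves the aryl pivalate reductively and reduces the diaryl ketone to the benzhydrol while benzyl and methyl ethers are inert; the carbinol centre forms racemic and is removed in step 11.

Step 11
Reactants: 22 racemic 2,4-bis(4-benzyloxybenzyl)-6-[(4-benzyloxyphenyl)(hydroxy)methyl]-5-methoxy-3-[2-(3-methoxyphenyl)ethyl]phenol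
Product: 23 2,4,6-tris(4-benzyloxybenzyl)-3-methoxy-5-[2-(3-methoxyphenyl)ethyl]phenol
Conditions: Et3SiH, TFA, CH2Cl2, 0 °C
Reagents that add atoms: none
Why: ionic hydrogenation, in which acid ionises the benzhydrol to a cation stabilised by the ortho-hydroxy and ortho-methoxy groups of ring A and by the 4-benzyloxyphenyl ring (the protonated ortho-quinone methide) and the silane delivers hydride; aryl benzyl ethers should survive brief cold TFA.

Step 12
Reactants: 23 2,4,6-tris(4-benzyloxybenzyl)-3-methoxy-5-[2-(3-methoxyphenyl)ethyl]phenol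
Product: 24 2,4,6-tris(4-hydroxybenzyl)-3-methoxy-5-[2-(3-methoxyphenyl)ethyl]phenol (CNP0285788.0)
Conditions: H2 (1 atm), Pd/C, EtOAc–MeOH, rt
Reagents that add atoms: none
Why: catalytic hydrogenolysis of the three aryl benzyl ethers, under which the diarylmethane C–C bonds and the methyl ethers are not cleaved.

**Compound list**

1 | 3-methoxyphenethyl bromide | COc1cccc(CCBr)c1 | starting material
2 | triethyl phosphonoacetate | CCOC(=O)CP(=O)(OCC)OCC | starting material
3 | ethyl 2-(diethoxyphosphoryl)-4-(3-methoxyphenyl)butanoate (racemic) | CCOC(=O)C(CCc1cccc(OC)c1)P(=O)(OCC)OCC | intermediate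
4 | 2-(4-benzyloxyphenyl)ethanol | OCCc1ccc(OCc2ccccc2)cc1 | starting material
5 | (4-benzyloxyphenyl)acetaldehyde | O=CCc1ccc(OCc2ccccc2)cc1 | intermediate
6 | ethyl (E)-4-(4-benzyloxyphenyl)-2-[2-(3-methoxyphenyl)ethyl]but-2-enoate | CCOC(=O)/C(CCc1cccc(OC)c1)=C/Cc1ccc(OCc2ccccc2)cc1 | intermediate
7 | (E)-4-(4-benzyloxyphenyl)-N-methoxy-2-[2-(3-methoxyphenyl)ethyl]-N-methylbut-2-enamide | CON(C)C(=O)/C(CCc1cccc(OC)c1)=C/Cc1ccc(OCc2ccccc2)cc1 | intermediate
8 | 4-benzyloxybenzyl chloride | ClCc1ccc(OCc2ccccc2)cc1 | starting material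
9 | 4-benzyloxybenzylmagnesium chloride | Cl[Mg]Cc1ccc(OCc2ccccc2)cc1 | intermediate (not isolated)
10 | (E)-1,5-bis(4-benzyloxyphenyl)-3-[2-(3-methoxyphenyl)ethyl]pent-3-en-2-one | O=C(Cc1ccc(OCc2ccccc2)cc1)/C(CCc1cccc(OC)c1)=C/Cc1ccc(OCc2ccccc2)cc1 | intermediate
11 | acetylene | C#C | starting material
12 | lithium acetylide | [Li]C#C | intermediate (not isolated)
13 | lithium (E)-3-(4-benzyloxybenzyl)-6-(4-benzyloxyphenyl)-4-[2-(3-methoxyphenyl)ethyl]hex-4-en-1-yn-3-olate (racemic) | [Li]OC(Cc1ccc(OCc2ccccc2)cc1)(C#C)/C(CCc1cccc(OC)c1)=C/Cc1ccc(OCc2ccccc2)cc1 | intermediate (not isolated)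
14 | (E)-3-(4-benzyloxybenzyl)-6-(4-benzyloxyphenyl)-4-[2-(3-methoxyphenyl)ethyl]hex-4-en-1-yn-3-yl pivalate (racemic) | CC(C)(C)C(=O)OC(Cc1ccc(OCc2ccccc2)cc1)(C#C)/C(CCc1cccc(OC)c1)=C/Cc1ccc(OCc2ccccc2)cc1 | intermediate
15 | 4-benzyloxybenzoyl chloride | O=C(Cl)c1ccc(OCc2ccccc2)cc1 | starting material
16 | (E)-4-(4-benzyloxybenzyl)-1,7-bis(4-benzyloxyphenyl)-5-[2-(3-methoxyphenyl)ethyl]-1-oxohept-5-en-2-yn-4-yl pivalate (racemic; key-step precursor) | CC(C)(C)C(=O)OC(Cc1ccc(OCc2ccccc2)cc1)(C#CC(=O)c1ccc(OCc2ccccc2)cc1)/C(CCc1cccc(OC)c1)=C/Cc1ccc(OCc2ccccc2)cc1 | intermediate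
17 | carbon monoxide | [C-]#[O+] | starting material
18 | (3E,5E)-2-(4-benzyloxybenzoyl)-4-(4-benzyloxybenzyl)-7-(4-benzyloxyphenyl)-5-[2-(3-methoxyphenyl)ethyl]-1-oxohepta-1,3,5-trien-3-yl pivalate (dienylketene; ketene and alkenyl group cis on the central alkene) | O=C=C(C(=O)c1ccc(OCc2ccccc2)cc1)/C(OC(=O)C(C)(C)C)=C(Cc1ccc(OCc2ccccc2)cc1)\C(CCc1cccc(OC)c1)=C\Cc1ccc(OCc2ccccc2)cc1 | intermediate (not isolated)
19 | 2-(4-benzyloxybenzoyl)-4,6-bis(4-benzyloxybenzyl)-5-[2-(3-methoxyphenyl)ethyl]-3-oxocyclohexa-1,5-dien-1-yl pivalate (racemic at the sp3 ring carbon) | O=C1C(C(=O)c2ccc(OCc3ccccc3)cc2)=C(OC(=O)C(C)(C)C)C(Cc2ccc(OCc3ccccc3)cc2)=C(CCc2cccc(OC)c2)C1Cc1ccc(OCc2ccccc2)cc1 | intermediate (not isolated)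
20 | 2-(4-benzyloxybenzoyl)-4,6-bis(4-benzyloxybenzyl)-3-hydroxy-5-[2-(3-methoxyphenyl)ethyl]phenyl pivalate (ring A with C3 pivalate, C4 aroyl, C5 OH) | COc1cccc(CCc2c(Cc3ccc(OCc4ccccc4)cc3)c(OC(=O)C(C)(C)C)c(C(=O)c3ccc(OCc4ccccc4)cc3)c(O)c2Cc2ccc(OCc3ccccc3)cc2)c1 | intermediate
21 | 2-(4-benzyloxybenzoyl)-4,6-bis(4-benzyloxybenzyl)-3-methoxy-5-[2-(3-methoxyphenyl)ethyl]phenyl pivalate | COc1cccc(CCc2c(Cc3ccc(OCc4ccccc4)cc3)c(OC(=O)C(C)(C)C)c(C(=O)c3ccc(OCc4ccccc4)cc3)c(OC)c2Cc2ccc(OCc3ccccc3)cc2)c1 | intermediate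
22 | 2,4-bis(4-benzyloxybenzyl)-6-[(4-benzyloxyphenyl)(hydroxy)methyl]-5-methoxy-3-[2-(3-methoxyphenyl)ethyl]phenol (racemic) | COc1cccc(CCc2c(Cc3ccc(OCc4ccccc4)cc3)c(O)c(C(O)c3ccc(OCc4ccccc4)cc3)c(OC)c2Cc2ccc(OCc3ccccc3)cc2)c1 | intermediate
23 | 2,4,6-tris(4-benzyloxybenzyl)-3-methoxy-5-[2-(3-methoxyphenyl)ethyl]phenol | COc1cccc(CCc2c(Cc3ccc(OCc4ccccc4)cc3)c(O)c(Cc3ccc(OCc4ccccc4)cc3)c(OC)c2Cc2ccc(OCc3ccccc3)cc2)c1 | intermediate
24 | 2,4,6-tris(4-hydroxybenzyl)-3-methoxy-5-[2-(3-methoxyphenyl)ethyl]phenol | COc1cccc(CCc2c(Cc3ccc(O)cc3)c(O)c(Cc3ccc(O)cc3)c(OC)c2Cc2ccc(O)cc2)c1 | target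

**Step count**

Total steps: 12. Longest linear sequence: 11 (steps 1, 3–12; the branch through step 2 is equally long).

**Steps most likely to fail**

1. Step 8 (proposed new method). The pivalate may shift 1,3 onto the aroyl-bearing alkyne carbon and drain the substrate through an allenyl ester into cyclopentenone-type products, or crowding around the carbene may slow CO uptake until the carbene decomposes. The fallback uses known chemistry, sets out from 1 and comes back at 23; ring A is taken from a bought arene instead of being built.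
   - Bromide 1 would be coupled under Li2CuCl4 catalysis (THF, 0 °C) with 3-benzyloxy-5-methoxyphenylmagnesium bromide F1, made from 1-benzyloxy-3-bromo-5-methoxybenzene and Mg, to give 1-benzyloxy-3-methoxy-5-[2-(3-methoxyphenyl)ethyl]benzene F2.
   - Hydrogenolysis (H2, Pd/C) would give 3-methoxy-5-[2-(3-methoxyphenyl)ethyl]phenol F3. Its three free ring positions, each ortho or para to both oxygens, are exactly C2, C4 and C6.
   - Exhaustive Friedel–Crafts benzylation with chloride 8 (3.3 equiv, ZnCl2, CH2Cl2, or in hexafluoroisopropanol) should give 23, which enters step 12.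
   - The price is under-benzylation and some benzylation of the pendant anisole-type rings, to be removed by chromatography.

2. Step 6. The acetylide may act as a base on the benzylic ketone (enolisation) instead of adding, and the very hindered tertiary alkoxide may be acylated only in part. The fallback sets out from 7 and comes back at 14; it changes which bond to the carbinol carbon is made last.
   - Commercial lithium (trimethylsilyl)acetylide on Weinreb amide 7 should give (E)-6-(4-benzyloxyphenyl)-4-[2-(3-methoxyphenyl)ethyl]-1-(trimethylsilyl)hex-4-en-1-yn-3-one F4, a ketone with no alpha hydrogen.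
   - Addition of Grignard reagent 9 (with LaCl3·2LiCl, THF, −78 °C) should give racemic (E)-3-(4-benzyloxybenzyl)-6-(4-benzyloxyphenyl)-4-[2-(3-methoxyphenyl)ethyl]-1-(trimethylsilyl)hex-4-en-1-yn-3-ol F5.
   - Separate O-acylation (LiHMDS, then PivCl, THF, −78 °C → rt, unreacted alcohol recycled) should give racemic (E)-3-(4-benzyloxybenzyl)-6-(4-benzyloxyphenyl)-4-[2-(3-methoxyphenyl)ethyl]-1-(trimethylsilyl)hex-4-en-1-yn-3-yl pivalate F6.
   - K2CO3 in MeOH removes the silyl group and returns 14.

3. Step 3. The enolisable arylacetaldehyde may self-condense, the new double bond may migrate into conjugation with the aryl ring under base, and the E/Z ratio may erode. The fallback sets out from 3 and comes back at 6; the aryl–CH2 bond is made by cross-coupling, so no arylacetaldehyde is needed.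
   - HWE olefination of 3 with commercial (tert-butyldimethylsilyloxy)acetaldehyde should give ethyl (E)-4-(tert-butyldimethylsilyloxy)-2-[2-(3-methoxyphenyl)ethyl]but-2-enoate F7.
   - HF·pyridine should give ethyl (E)-4-hydroxy-2-[2-(3-methoxyphenyl)ethyl]but-2-enoate F8.
   - CBr4/PPh3 should give ethyl (E)-4-bromo-2-[2-(3-methoxyphenyl)ethyl]but-2-enoate F9.
   - Suzuki–Miyaura allyl–aryl coupling of F9 with 4-benzyloxyphenylboronic acid (Pd(PPh3)4, K2CO3, toluene, 80 °C) should place the aryl group at the unsubstituted allyl terminus and give 6.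

**Further compounds**

F1 | step 8 | 3-benzyloxy-5-methoxyphenylmagnesium bromide | COc1cc(OCc2ccccc2)cc([Mg]Br)c1
F2 | step 8 | 1-benzyloxy-3-methoxy-5-[2-(3-methoxyphenyl)ethyl]benzene | COc1cccc(CCc2cc(OC)cc(OCc3ccccc3)c2)c1
F3 | step 8 | 3-methoxy-5-[2-(3-methoxyphenyl)ethyl]phenol | COc1cccc(CCc2cc(O)cc(OC)c2)c1
F4 | step 6 | (E)-6-(4-benzyloxyphenyl)-4-[2-(3-methoxyphenyl)ethyl]-1-(trimethylsilyl)hex-4-en-1-yn-3-one | C[Si](C)(C)C#CC(=O)/C(CCc1cccc(OC)c1)=C/Cc1ccc(OCc2ccccc2)cc1
F5 | step 6 | (E)-3-(4-benzyloxybenzyl)-6-(4-benzyloxyphenyl)-4-[2-(3-methoxyphenyl)ethyl]-1-(trimethylsilyl)hex-4-en-1-yn-3-ol (racemic) | C[Si](C)(C)C#CC(O)(Cc1ccc(OCc2ccccc2)cc1)/C(CCc1cccc(OC)c1)=C/Cc1ccc(OCc2ccccc2)cc1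
F6 | step 6 | (E)-3-(4-benzyloxybenzyl)-6-(4-benzyloxyphenyl)-4-[2-(3-methoxyphenyl)ethyl]-1-(trimethylsilyl)hex-4-en-1-yn-3-yl pivalate (racemic) | CC(C)(C)C(=O)OC(Cc1ccc(OCc2ccccc2)cc1)(C#C[Si](C)(C)C)/C(CCc1cccc(OC)c1)=C/Cc1ccc(OCc2ccccc2)cc1
F7 | step 3 | ethyl (E)-4-(tert-butyldimethylsilyloxy)-2-[2-(3-methoxyphenyl)ethyl]but-2-enoate | CCOC(=O)/C(CCc1cccc(OC)c1)=C/CO[Si](C)(C)C(C)(C)C
F8 | step 3 | ethyl (E)-4-hydroxy-2-[2-(3-methoxyphenyl)ethyl]but-2-enoate | CCOC(=O)/C(CCc1cccc(OC)c1)=C/CO
F9 | step 3 | ethyl (E)-4-bromo-2-[2-(3-methoxyphenyl)ethyl]but-2-enoate | CCOC(=O)/C(CCc1cccc(OC)c1)=C/CBr
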